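**Retrosynthetic overview**
1. The C11=C12 E-alkene comes from dehydration of homoallylic alcohol 35; the quaternary C-10 comes from a chiral phosphoric acid-catalysed allylboration of aldehyde 34 with allylboronate 20.
2. The right half 20 comes from (R)-ketone 6 by two methylalumination/Negishi cycles that fix both trisubstituted E-alkenes.
3. The left half 34 comes from ring ester 28 by Wittig, conjugate reduction, formyl-olefination and organocatalytic transfer hydrogenation (sets C-13).
4. The only ring is closed once, by a cation–olefin cyclisation of the open-chain silyl dienoate 26, itself made from (S)-ketone 22.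
5. Ketones 6 and 22 come from one new reaction: an imidodiphosphorimidate-catalysed conjugate SE2′ allylation of methyl vinyl ketone with a tiglylsilane, run with mirror-image catalysts.

Assumption: the sense of induction of the new step is unknown, so "IDPi-A" is defined as the enantiomer of the chiral imidodiphosphorimidate acid (two 3,3′-diaryl-BINOL units, N-triflyl groups) that gives (5R)-6 and "ent-IDPi-A" as its mirror image; the TRIP enantiomers in steps 15 and 16 are chosen by analogy with citral reduction and with allylboration of simple aldehydes. Locants C-10, C-11, C-13 refer to the pentadecatriene name of 36.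

**Route**

Step 1
Reactants: 1 (E)-2-bromobut-2-ene; 2 [(trimethylsilyl)methyl]magnesium chloride
Product: 3 (E)-trimethyl(2-methylbut-2-en-1-yl)silane
Conditions: Pd(PPh3)4 (2 mol%), THF, 50 °C
Reagents that add atoms: none
Why: Kumada coupling of an alkenyl bromide with Me3SiCH2MgCl is a standard allylsilane synthesis and retains the E geometry.

Step 2
Reactants: 3 (E)-trimethyl(2-methylbut-2-en-1-yl)silane; 4 but-3-en-2-one
Product: 6 (5R)-5,6-dimethylhept-6-en-2-one, via silyl enol ether 5 (not isolated)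
Conditions: IDPi-A (2 mol%), toluene, −60 °C; then 1 M HCl, THF, 0 °C
Reagents that add atoms: none
Why: Proposed new method: an enantioselective conjugate Hosomi–Sakurai (SE2′) allylation of an enone in which the only new stereocentre is born on the allylsilane carbon; a trace of 3 silylates the acid, the silylium ion pair activates 4 as an O-silyl oxocarbenium ion inside the confined chiral anion, the γ-carbon of 3 adds to the unsubstituted β-carbon with one face of the E-alkene exposed, and the β-silyl cation returns Me3Si+ to give 5 and turn the catalyst over; the closest known reactions are the imidodiphosphorimidate-catalysed Hosomi–Sakurai allylation of aldehydes and Mukaiyama–Michael additions, and the racemic TiCl4-mediated Sakurai conjugate allylation of enones.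

Step 3
Reactants: 6 (5R)-5,6-dimethylhept-6-en-2-one
Product: 9 (5R)-5,6-dimethylhept-6-en-1-yne, via enol phosphate 7 (not isolated), via lithium acetylide 8 (not isolated)
Conditions: LiN(i-Pr)2 (1.05 equiv), THF, −78 °C; ClP(O)(OEt)2; then LiN(i-Pr)2 (2.3 equiv), −78 °C → rt; H2O
Reagents that add atoms: none
Why: Kinetic enolisation on the methyl side, O-phosphorylation and double elimination is the Negishi methyl ketone to terminal alkyne protocol; the stereocentre is γ to the carbonyl and is not touched.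

Step 4
Reactants: 9 (5R)-5,6-dimethylhept-6-en-1-yne
Product: 11 (1E,5R)-1-iodo-2,5,6-trimethylhepta-1,6-diene, via alkenylalane 10 (not isolated)
Conditions: AlMe3 (2 equiv), Cp2ZrCl2 (0.2 equiv), CH2Cl2, 0 °C → rt; then I2, THF, −30 °C
Reagents that add atoms: trimethylaluminium, C[Al](C)C; iodine, II
Why: Negishi zirconium-catalysed methylalumination adds Me and Al syn across the terminal alkyne only (the 1,1-disubstituted alkene is inert) and iodinolysis retains geometry, giving the E-alkenyl iodide.

Step 5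
Reactants: 11 (1E,5R)-1-iodo-2,5,6-trimethylhepta-1,6-diene; 12 (4-bromobut-1-yn-1-yl)trimethylsilane
Product: 15 (5E,9R)-6,9,10-trimethylundeca-5,10-dien-1-yne, via organozinc bromide 13 (not isolated), via silylated enyne 14 (not isolated)
Conditions: 12, Zn dust, LiCl, THF, 40 °C; then 11, Pd(dppf)Cl2 (3 mol%), THF, rt; then K2CO3, MeOH, rt
Reagents that add atoms: none
Why: Negishi sp2–sp3 coupling of the alkylzinc with the alkenyl iodide proceeds with retention of the E geometry, and methanolysis removes the alkynyl silyl group.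

Step 6
Reactants: 15 (5E,9R)-6,9,10-trimethylundeca-5,10-dien-1-yne
Product: 17 (1E,5E,9R)-1-iodo-2,6,9,10-tetramethylundeca-1,5,10-triene, via alkenylalane 16 (not isolated)
Conditions: AlMe3 (2 equiv), Cp2ZrCl2 (0.2 equiv), CH2Cl2, 0 °C → rt; then I2, THF, −30 °C
Reagents that add atoms: trimethylaluminium, C[Al](C)C; iodine, II
Why: A second Negishi methylalumination/iodinolysis sets the second trisubstituted E-alkene; tri- and 1,1-disubstituted alkenes do not react.

Step 7
Reactants: 17 (1E,5E,9R)-1-iodo-2,6,9,10-tetramethylundeca-1,5,10-triene; 18 2-(iodomethyl)-4,4,5,5-tetramethyl-1,3,2-dioxaborolane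
Product: 20 4,4,5,5-tetramethyl-2-[(2E,6E,10R)-3,7,10,11-tetramethyldodeca-2,6,11-trien-1-yl]-1,3,2-dioxaborolane, via borylmethylzinc iodide 19 (not isolated)
Conditions: 18, Zn dust, THF, rt; then 17, Pd(PPh3)4 (5 mol%), THF, 50 °C
Reagents that add atoms: none
Why: Negishi coupling of the borylmethylzinc reagent with an alkenyl iodide gives the allylboronate with the 2E geometry fixed by the iodide, with no π-allyl intermediate that could scramble it.

Step 8
Reactants: 3 (E)-trimethyl(2-methylbut-2-en-1-yl)silane; 4 but-3-en-2-one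
Product: 22 (5S)-5,6-dimethylhept-6-en-2-one, via silyl enol ether 21 (not isolated)
Conditions: ent-IDPi-A (2 mol%), toluene, −60 °C; then 1 M HCl, THF, 0 °C
Reagents that add atoms: none
Why: Proposed new method: the same silylium ion-pair conjugate SE2′ allylation as in step 2, run with the mirror-image catalyst so that the opposite face of the E-allylsilane adds to the bound enone and the (S) centre (later the ring C-3) is set; closest known reactions are again the imidodiphosphorimidate-catalysed Hosomi–Sakurai and Mukaiyama–Michael reactions.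

Step 9
Reactants: 22 (5S)-5,6-dimethylhept-6-en-2-one
Product: 25 methyl (6S)-6,7-dimethyloct-7-en-2-ynoate, via enol phosphate 23 (not isolated), via lithium acetylide 24 (not isolated)
Conditions: LiN(i-Pr)2 (1.05 equiv), THF, −78 °C; ClP(O)(OEt)2; LiN(i-Pr)2 (2.3 equiv), −78 °C → rt; then ClCO2Me (2 equiv), −78 °C
Reagents that add atoms: methyl chloroformate, COC(=O)Cl
Why: The same Negishi ketone-to-alkyne sequence, with the lithium acetylide acylated in the same flask to give the ynoate.

Step 10
Reactants: 25 methyl (6S)-6,7-dimethyloct-7-en-2-ynoate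
Product: 26 methyl (2E,6S)-6,7-dimethyl-3-[(trimethylsilyl)methyl]octa-2,7-dienoate
Conditions: (Me3SiCH2)2CuLi (1.3 equiv, from Me3SiCH2Li and CuI), THF, −78 °C; MeOH, −78 °C
Reagents that add atoms: (trimethylsilyl)methyllithium, C[Si](C)(C)C[Li]
Why: Syn carbocupration of an alkynoate at −78 °C with protonation under retention places the ester cis to the alkyl chain, giving the 2E γ-silyl enoate.

Step 11
Reactants: 26 methyl (2E,6S)-6,7-dimethyl-3-[(trimethylsilyl)methyl]octa-2,7-dienoate
Product: 28 methyl (1S,3S)-2,2,3-trimethyl-6-methylidenecyclohexane-1-carboxylate, via tertiary chloride 27 (not isolated)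
Conditions: anhydrous HCl (1.1 equiv), CH2Cl2, −40 °C; then TiCl4 (2.2 equiv), −78 °C; aq. NaHCO3
Reagents that add atoms: none
Why: Markovnikov HCl addition to the 1,1-disubstituted alkene gives 27, TiCl4 ionises it and the cation is trapped at the α-carbon of the γ-silyl enoate in a vinylogous Hosomi–Sakurai cation–olefin cyclisation, with loss of Me3SiCl fixing the exocyclic methylene; in the chair transition state the existing methyl is equatorial and the ester, cis to the tether on the 2E alkene, is forced axial, which sets C-1 (S) trans to the C-3 methyl.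

Step 12
Reactants: 28 methyl (1S,3S)-2,2,3-trimethyl-6-methylidenecyclohexane-1-carboxylate
Product: 30 (3E)-4-[(1S,3S)-2,2,3-trimethyl-6-methylidenecyclohexyl]but-3-en-2-one, via aldehyde 29 (not isolated)
Conditions: i-Bu2AlH (1.1 equiv), CH2Cl2, −78 °C; aq. potassium sodium tartrate (KNaC4H4O6); crude 29, Ph3P=CHC(O)CH3 (2 equiv), toluene, 90 °C
Reagents that add atoms: 1-(triphenyl-λ5-phosphanylidene)propan-2-one, CC(=O)C=P(c1ccccc1)(c1ccccc1)c1ccccc1
Why: The hindered ester stops at the aldehyde stage with i-Bu2AlH at −78 °C, and the neutral stabilised Wittig reagent gives the E-enone without epimerising or conjugating the α-chiral β,γ-unsaturated aldehyde.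

Step 13
Reactants: 30 (3E)-4-[(1S,3S)-2,2,3-trimethyl-6-methylidenecyclohexyl]but-3-en-2-one
Product: 31 4-[(1S,3S)-2,2,3-trimethyl-6-methylidenecyclohexyl]butan-2-one
Conditions: [(Ph3P)CuH]6 (3 mol%), PhMe2SiH (1.5 equiv), t-BuOH (1.5 equiv), toluene, rt
Reagents that add atoms: none
Why: CuH conjugate reduction is selective for the enone C=C and leaves the isolated exocyclic alkene alone.

Step 14
Reactants: 31 4-[(1S,3S)-2,2,3-trimethyl-6-methylidenecyclohexyl]butan-2-one
Product: 33 (2E/Z)-3-methyl-5-[(1S,3S)-2,2,3-trimethyl-6-methylidenecyclohexyl]pent-2-enal, via unsaturated imine 32 (not isolated)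
Conditions: (EtO)2P(O)CH2CH=N-c-C6H11 (1.5 equiv), NaH, THF, 0 °C → rt; then aq. oxalic acid, rt
Reagents that add atoms: diethyl [2-(cyclohexylimino)ethyl]phosphonate, CCOP(=O)(CC=NC1CCCCC1)OCC; water, O
Why: Horner–Wadsworth–Emmons formyl-olefination of the methyl ketone and imine hydrolysis give the β,β-disubstituted enal; the E/Z mixture is acceptable because the next step is stereoconvergent.

Step 15
Reactants: 33 (2E/Z)-3-methyl-5-[(1S,3S)-2,2,3-trimethyl-6-methylidenecyclohexyl]pent-2-enal
Product: 34 (3S)-3-methyl-5-[(1S,3S)-2,2,3-trimethyl-6-methylidenecyclohexyl]pentanal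
Conditions: morpholinium (S)-TRIP salt (20 mol%), Hantzsch ester (1.2 equiv), dioxane, 50 °C
Reagents that add atoms: none
Why: Organocatalytic iminium transfer hydrogenation with a chiral phosphate counteranion: E and Z iminium ions interconvert and hydride is delivered to one face, setting C-3 (S) as in the reduction of citral to citronellal.

Step 16
Reactants: 34 (3S)-3-methyl-5-[(1S,3S)-2,2,3-trimethyl-6-methylidenecyclohexyl]pentanal; 20 4,4,5,5-tetramethyl-2-[(2E,6E,10R)-3,7,10,11-tetramethyldodeca-2,6,11-trien-1-yl]-1,3,2-dioxaborolane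
Product: 35 (3R,6E,10S,11R,13S)-10-ethenyl-2,3,6,10,13-pentamethyl-15-[(1S,3S)-2,2,3-trimethyl-6-methylidenecyclohexyl]pentadeca-1,6-dien-11-ol
Conditions: (S)-TRIP (10 mol%), 4 Å molecular sieves, toluene, −20 °C → rt; aqueous work-up
Reagents that add atoms: none
Why: Chiral phosphoric acid-catalysed allylboration through a closed chair: the acid binds the boronate oxygen and the formyl hydrogen and directs Si-face attack, and the 2E boronate places the chain equatorial and the methyl axial, so the carbinol (11R) and the vinyl-bearing quaternary centre (10S) are set together under catalyst control.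

Step 17
Reactants: 35 (3R,6E,10S,11R,13S)-10-ethenyl-2,3,6,10,13-pentamethyl-15-[(1S,3S)-2,2,3-trimethyl-6-methylidenecyclohexyl]pentadeca-1,6-dien-11-ol
Product: 36 (3R,6E,10S,11E,13S)-10-ethenyl-2,3,6,10,13-pentamethyl-15-[(1S,3S)-2,2,3-trimethyl-6-methylidenecyclohexyl]pentadeca-1,6,11-triene
Conditions: Burgess reagent (Et3N+SO2N−CO2Me, 2 equiv), toluene, 70 °C
Reagents that add atoms: none
Why: Burgess syn-elimination of the sulfamate can only go toward C-12 because C-10 is quaternary, giving the E-alkene as the single regioisomer without touching the five stereocentres.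

**Compound list**
1 | (E)-2-bromobut-2-ene | C/C=C(\C)Br | starting material
2 | [(trimethylsilyl)methyl]magnesium chloride | C[Si](C)(C)C[Mg]Cl | starting material
3 | (E)-trimethyl(2-methylbut-2-en-1-yl)silane | C/C=C(\C)C[Si](C)(C)C | intermediate
4 | but-3-en-2-one (methyl vinyl ketone) | CC(=O)C=C | starting material
5 | trimethyl{[(5R)-5,6-dimethylhepta-2,6-dien-2-yl]oxy}silane (enol ether geometry not defined) | CC(=CC[C@@H](C)C(=C)C)O[Si](C)(C)C | intermediate
6 | (5R)-5,6-dimethylhept-6-en-2-one | CC(=O)CC[C@@H](C)C(=C)C | intermediate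
7 | diethyl (5R)-5,6-dimethylhepta-1,6-dien-2-yl phosphate | CCOP(=O)(OCC)OC(=C)CC[C@@H](C)C(=C)C | intermediate
8 | lithium (5R)-5,6-dimethylhept-6-en-1-yn-1-ide | [Li]C#CCC[C@@H](C)C(=C)C | intermediate
9 | (5R)-5,6-dimethylhept-6-en-1-yne | C#CCC[C@@H](C)C(=C)C | intermediate
10 | dimethyl[(1E,5R)-2,5,6-trimethylhepta-1,6-dien-1-yl]alane | C/C(=C\[Al](C)C)CC[C@@H](C)C(=C)C | intermediate
11 | (1E,5R)-1-iodo-2,5,6-trimethylhepta-1,6-diene | C/C(=C\I)CC[C@@H](C)C(=C)C | intermediate
12 | (4-bromobut-1-yn-1-yl)trimethylsilane | C[Si](C)(C)C#CCCBr | starting material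
13 | bromo[4-(trimethylsilyl)but-3-yn-1-yl]zinc | C[Si](C)(C)C#CCC[Zn]Br | intermediate
14 | trimethyl[(5E,9R)-6,9,10-trimethylundeca-5,10-dien-1-yn-1-yl]silane | C[Si](C)(C)C#CCC/C=C(\C)CC[C@@H](C)C(=C)C | intermediate
15 | (5E,9R)-6,9,10-trimethylundeca-5,10-dien-1-yne | C#CCC/C=C(\C)CC[C@@H](C)C(=C)C | intermediate
16 | dimethyl[(1E,5E,9R)-2,6,9,10-tetramethylundeca-1,5,10-trien-1-yl]alane | C/C(=C\[Al](C)C)CC/C=C(\C)CC[C@@H](C)C(=C)C | intermediate
17 | (1E,5E,9R)-1-iodo-2,6,9,10-tetramethylundeca-1,5,10-triene | C/C(=C\I)CC/C=C(\C)CC[C@@H](C)C(=C)C | intermediate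
18 | 2-(iodomethyl)-4,4,5,5-tetramethyl-1,3,2-dioxaborolane | CC1(C)OB(CI)OC1(C)C | starting material
19 | iodo[(4,4,5,5-tetramethyl-1,3,2-dioxaborolan-2-yl)methyl]zinc | CC1(C)OB(C[Zn]I)OC1(C)C | intermediate
20 | 4,4,5,5-tetramethyl-2-[(2E,6E,10R)-3,7,10,11-tetramethyldodeca-2,6,11-trien-1-yl]-1,3,2-dioxaborolane | C/C(=C\CB1OC(C)(C)C(C)(C)O1)CC/C=C(\C)CC[C@@H](C)C(=C)C | intermediate
21 | trimethyl{[(5S)-5,6-dimethylhepta-2,6-dien-2-yl]oxy}silane (enol ether geometry not defined) | CC(=CC[C@H](C)C(=C)C)O[Si](C)(C)C | intermediate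
22 | (5S)-5,6-dimethylhept-6-en-2-one | CC(=O)CC[C@H](C)C(=C)C | intermediate
23 | diethyl (5S)-5,6-dimethylhepta-1,6-dien-2-yl phosphate | CCOP(=O)(OCC)OC(=C)CC[C@H](C)C(=C)C | intermediate
24 | lithium (5S)-5,6-dimethylhept-6-en-1-yn-1-ide | [Li]C#CCC[C@H](C)C(=C)C | intermediate
25 | methyl (6S)-6,7-dimethyloct-7-en-2-ynoate | COC(=O)C#CCC[C@H](C)C(=C)C | intermediate
26 | methyl (2E,6S)-6,7-dimethyl-3-[(trimethylsilyl)methyl]octa-2,7-dienoate | COC(=O)/C=C(/C[Si](C)(C)C)CC[C@H](C)C(=C)C | intermediate
27 | methyl (2E,6S)-7-chloro-6,7-dimethyl-3-[(trimethylsilyl)methyl]oct-2-enoate | COC(=O)/C=C(/C[Si](C)(C)C)CC[C@H](C)C(C)(C)Cl | intermediate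
28 | methyl (1S,3S)-2,2,3-trimethyl-6-methylidenecyclohexane-1-carboxylate | COC(=O)[C@H]1C(=C)CC[C@H](C)C1(C)C | intermediate
29 | (1S,3S)-2,2,3-trimethyl-6-methylidenecyclohexane-1-carbaldehyde | O=C[C@H]1C(=C)CC[C@H](C)C1(C)C | intermediate
30 | (3E)-4-[(1S,3S)-2,2,3-trimethyl-6-methylidenecyclohexyl]but-3-en-2-one | CC(=O)/C=C/[C@H]1C(=C)CC[C@H](C)C1(C)C | intermediate
31 | 4-[(1S,3S)-2,2,3-trimethyl-6-methylidenecyclohexyl]butan-2-one | CC(=O)CC[C@H]1C(=C)CC[C@H](C)C1(C)C | intermediate
32 | N-cyclohexyl-3-methyl-5-[(1S,3S)-2,2,3-trimethyl-6-methylidenecyclohexyl]pent-2-en-1-imine (E/Z mixture) | CC(CC[C@H]1C(=C)CC[C@H](C)C1(C)C)=CC=NC1CCCCC1 | intermediate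
33 | (2E/Z)-3-methyl-5-[(1S,3S)-2,2,3-trimethyl-6-methylidenecyclohexyl]pent-2-enal (2E isomer drawn) | C/C(CC[C@H]1C(=C)CC[C@H](C)C1(C)C)=C\C=O | intermediate
34 | (3S)-3-methyl-5-[(1S,3S)-2,2,3-trimethyl-6-methylidenecyclohexyl]pentanal | O=CC[C@@H](C)CC[C@H]1C(=C)CC[C@H](C)C1(C)C | intermediate
35 | (3R,6E,10S,11R,13S)-10-ethenyl-2,3,6,10,13-pentamethyl-15-[(1S,3S)-2,2,3-trimethyl-6-methylidenecyclohexyl]pentadeca-1,6-dien-11-ol | C=C[C@@](C)([C@H](O)C[C@@H](C)CC[C@H]1C(=C)CC[C@H](C)C1(C)C)CC/C=C(\C)CC[C@@H](C)C(=C)C | intermediate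
36 | (3R,6E,10S,11E,13S)-10-ethenyl-2,3,6,10,13-pentamethyl-15-[(1S,3S)-2,2,3-trimethyl-6-methylidenecyclohexyl]pentadeca-1,6,11-triene (CNP0293684.2) | C=C[C@@](C)(/C=C/[C@@H](C)CC[C@H]1C(=C)CC[C@H](C)C1(C)C)CC/C=C(\C)CC[C@@H](C)C(=C)C | target

**Step count and risks**

Total steps: 17. Longest linear sequence: 11 (steps 1, 8, 9, 10, 11, 12, 13, 14, 15, 16, 17).

Steps 2 and 8 (the proposed new conjugate SE2′ allylation). Risks are 1,2-addition or annulation instead of conjugate allylation, and low enantioselectivity because the stereocentre forms on the nucleophile. The fallback uses known copper-catalysed asymmetric allylic alkylation; it sets out from 4 and 1 and comes back at 6 (and at 22 with the mirror-image ligand). Ketone 4 is treated with HBr and ethylene glycol to give 2-(2-bromoethyl)-2-methyl-1,3-dioxolane F1, which Mg turns into bromo[2-(2-methyl-1,3-dioxolan-2-yl)ethyl]magnesium F2. Bromide 1 is lithiated with t-BuLi and trapped with paraformaldehyde to give (E)-2-methylbut-2-en-1-ol F3, which MsCl and LiCl convert into (E)-1-chloro-2-methylbut-2-ene F4. SN2′ alkylation of F4 with F2 (Cu(O2CC4H3S) 3 mol%, chiral phosphoramidite, CH2Cl2, −78 °C) gives 2-[(3R)-3,4-dimethylpent-4-en-1-yl]-2-methyl-1,3-dioxolane F5, and aqueous HCl releases 6. The mirror-image ligand gives 2-[(3S)-3,4-dimethylpent-4-en-1-yl]-2-methyl-1,3-dioxolane F6 and from it 22.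

Step 11 (cyclisation). Risks are a 1,2-hydride shift in the tertiary cation next to the methyl-bearing stereocentre (erosion of that centre, five-membered ring by-products) and incomplete trans selectivity. The fallback moves the methylene installation after ring closure and uses thermodynamic control at C-1; it sets out from 22 and comes back at 28. Ketone 22 is carboxylated (NaH, (MeO)2CO, THF, reflux) to methyl (6S)-6,7-dimethyl-3-oxooct-7-enoate F7. SnCl4 in CH2Cl2 cyclises it through the tin enolate, the classical keto-ester cation–olefin cyclisation, to methyl (3S)-2,2,3-trimethyl-6-oxocyclohexane-1-carboxylate F8. Wittig methylenation (Ph3P=CH2, THF) gives 28 together with its C-1 epimer methyl (1R,3S)-2,2,3-trimethyl-6-methylidenecyclohexane-1-carboxylate F9. Equilibration with NaOMe in MeOH (the axial ester is expected to be favoured by allylic strain with the exocyclic methylene, but the ratio is not known) and chromatography deliver 28.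

Step 16 (allylboration). Risks are low reactivity of the hindered γ,γ-disubstituted boronate and weak facial control with an aliphatic aldehyde. The fallback replaces boron by catalytic asymmetric chromium allylation; it sets out from 15 and 34 and comes back at 35. Enyne 15 is methylaluminated (AlMe3, Cp2ZrCl2), converted into the aluminate with n-BuLi and trapped with paraformaldehyde to give (2E,6E,10R)-3,7,10,11-tetramethyldodeca-2,6,11-trien-1-ol F10. PBr3 at −20 °C gives (2E,6E,10R)-1-bromo-3,7,10,11-tetramethyldodeca-2,6,11-triene F11. Nozaki–Hiyama–Kishi allylation of 34 with F11 (CrCl2 10 mol%, Mn, Me3SiCl, chiral bis(oxazolinyl)carbazole ligand, THF) gives the trimethylsilyl ether of 35 F12, and Bu4NF releases 35.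

Further compounds
F1 | step 2 | 2-(2-bromoethyl)-2-methyl-1,3-dioxolane | CC1(CCBr)OCCO1
F2 | step 2 | bromo[2-(2-methyl-1,3-dioxolan-2-yl)ethyl]magnesium | CC1(CC[Mg]Br)OCCO1
F3 | step 2 | (E)-2-methylbut-2-en-1-ol | C/C=C(\C)CO
F4 | step 2 | (E)-1-chloro-2-methylbut-2-ene | C/C=C(\C)CCl
F5 | step 2 | 2-[(3R)-3,4-dimethylpent-4-en-1-yl]-2-methyl-1,3-dioxolane | CC1(CC[C@@H](C)C(=C)C)OCCO1
F6 | step 2 | 2-[(3S)-3,4-dimethylpent-4-en-1-yl]-2-methyl-1,3-dioxolane | CC1(CC[C@H](C)C(=C)C)OCCO1
F7 | step 11 | methyl (6S)-6,7-dimethyl-3-oxooct-7-enoate | COC(=O)CC(=O)CC[C@H](C)C(=C)C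
F8 | step 11 | methyl (3S)-2,2,3-trimethyl-6-oxocyclohexane-1-carboxylate (C-1 epimers) | COC(=O)C1C(=O)CC[C@H](C)C1(C)C
F9 | step 11 | methyl (1R,3S)-2,2,3-trimethyl-6-methylidenecyclohexane-1-carboxylate | COC(=O)[C@@H]1C(=C)CC[C@H](C)C1(C)C
F10 | step 16 | (2E,6E,10R)-3,7,10,11-tetramethyldodeca-2,6,11-trien-1-ol | C/C(=C\CO)CC/C=C(\C)CC[C@@H](C)C(=C)C
F11 | step 16 | (2E,6E,10R)-1-bromo-3,7,10,11-tetramethyldodeca-2,6,11-triene | C/C(=C\CBr)CC/C=C(\C)CC[C@@H](C)C(=C)C
F12 | step 16 | trimethylsilyl ether of 35 | C=C[C@@](C)([C@H](O[Si](C)(C)C)C[C@@H](C)CC[C@H]1C(=C)CC[C@H](C)C1(C)C)CC/C=C(\C)CC[C@@H](C)C(=C)C
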